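# A 15β-hydroxylated C20 gibberellin triacid by an interrupted Nazarov cascade: synthesis design

## The problem

The target, 15β-hydroxy-ent-gibberell-16-ene-7,19,20-trioic acid, is a C20 gibberellin in which cyclohexane ring A and cyclopentane ring B share C5–C10, ring B shares C8–C9 with cyclohexane ring C, and the C15–C16 bridge across C8 and C13 closes ring D, a bicyclo[3.2.1]octane that carries the C16=C17 methylene and the C15 hydroxyl. C4, C8 and C10 are quaternary, and eight stereocentres (C4, C5, C6, C8, C9, C10, C13, C15) must be set. Throughout, β denotes the face of ring B that bears H5, H9, C7 and C15 and α the face of C14, C19 and C20; the 15-hydroxyl of the target lies on the face of ring D turned toward C9 (15β, anti to C14), and tetracyclic intermediates are named on the ent-gibberellane skeleton with α and β in this sense. C13 dictates C8, because the two-carbon bridge can span only one face of ring C, and C9 and C10 are tied to each other if their bond is made stereospecifically. C5 and C6 can be set late against the α-axial groups on C4 and C10 and C15 by the shape of ring D, whereas C4 and C13 have no neighbour to lean on and must enter enantiopure. The 15-hydroxy-16-ene rearranges to a 16-methyl 15-ketone in acid, and the exocyclic alkene rules out hydrogenation, hydrogenolysis and ozonolysis once it exists. C19 and C20 are 1,3-diaxial, so a free C20 hydroxyl closes on a C19 ester to a δ-lactone (a 15α-hydroxyl can close on C7 likewise), and both tertiary esters resist hydroxide. The enabling feature is that C6 of ring B carries only the one-carbon carboxyl C7, so C6 can be a ketone flanked by C5 and C8: with C5=C10 in ring A and C8=C9 in ring C this is a cross-conjugated dienone whose 4π closure makes C9–C10 and leaves a cation at C8, the very atom that must receive C15 from a side chain on C13.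

## Retrosynthesis

**28 ⇐ 27 ⇐ 26 ⇐ 25 ⇐ 24 ⇐ 23 (no skeletal bond cut).** The acids are freed last from dimethyl ester 27 by thiolate demethylation, which attacks the ester methyl groups and so is indifferent to the shielding of C19 and needs no acid. The 15β-alcohol of 27 comes from enone 26 by hydride delivery to the exo face. SeO2 hydroxylation of the 16-ene 23 should place oxygen on that same exo face and give the 15α-alcohol 24, so an oxidation–reduction is needed in any case. The oxidation is therefore made to do two jobs: after desilylation of 24, one chromic acid treatment of diol 25 gives both the 15-ketone and the C20 acid. C20 stays silylated until just before this oxidation because of the lactone problem. Compound 23 is simpler by the C15 oxygen and by two oxidation levels at C20.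

**23 ⇐ 22 ⇐ 21 ⇐ 20 (cut C6–C7).** The key step needs a C6 ketone, and C7 is then added by carbonylation of enol triflate 21. This homologation copes with a carbonyl hemmed in by quaternary C8 and by C5, where olefination-type homologations of ketone 20 would struggle. It also gives enoate 22, whose conjugate reduction sets C5 by protonation anti to the α-axial C19 and C20 groups and C6 by equilibration. The forward steps must enolize toward C5 (the only α-hydrogen), carbonylate a hindered triflate, and reduce without touching the 16-ene.

**20 ⇐ 18 (cut C9–C10 and C8–C15; key step).** Lewis acid activation of dienone 18 should close ring B by conrotatory 4π electrocyclization, and the oxyallyl cation should then be captured at C8 by the allylsilane on C13, closing ring D and leaving the 16-methylene. The neighbouring cuts, ring B by aldol or Dieckmann chemistry on a preformed C8 quaternary centre, or ring D by a separate enolate alkylation, each need C8 and C10 to be built one at a time. Here both quaternary ring-fusion carbons, two rings and three stereocentres (C8, C9, C10) arise from two monocyclic cyclohexenes. C20 is carried as a silyloxymethyl group because an ester on C10 would make that dienone terminus electron-poor. C4 is already quaternary, which blocks proton loss from the cation on the ring A side. The step must rotate in the right sense relative to C4 and C13.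

**18 ⇐ 17 + 9 + CO (cut C5–C6 and C6–C8).** A carbonylative Stille coupling joins the ring A enol triflate 17 and the ring C alkenylstannane 9 with carbon monoxide as C6. Both partners derive from ketones, so the positions of both double bonds are defined. The alternative, addition of a ring C alkenyllithium to a ring A aldehyde followed by oxidation, is two steps longer and is kept as the fallback.

**9 ⇐ 8 ⇐ 6 ⇐ 5 ⇐ 3 ⇐ 2 ⇐ 1 (ring C).** Conjugate addition of the silylmethylvinyl group to cyclohexenone would give the carbon skeleton at once. It leaves a 3-substituted cyclohexanone, though, whose conversion to the C8=C9 enol triflate is not regioselective. Instead the carboxyl of commercial (R)-cyclohex-3-ene-1-carboxylic acid 1 marks C8 by iodolactonization (2). Elimination gives allylic lactone 3. The lactone carbonyl becomes the allylsilane (5) by double silylmethyl addition and Peterson elimination. Oxidation gives enone 6, and conjugate reduction with enolate trapping delivers triflate 8 as a single regioisomer. C13 comes from the chiral pool and is never enolizable.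

**17 ⇐ 16 ⇐ 15 ⇐ 14 ⇐ 12 ⇐ 10 + 11 (ring A).** The C4 quaternary centre is set by auxiliary-controlled methylation of the valine tert-butyl ester enamine 12 of methyl 2-oxocyclohexane-1-carboxylate 10. Because C4 is then quaternary, ketone 14 can enolize only toward the future C10. This places C20 by a formaldehyde aldol (15) and, after silylation (16), gives the tetrasubstituted enol triflate 17 without regiochemical choice.

## Roads not taken

Alternative 1: The cut is C4–C5, with ring A closed afterwards by metathesis. In the forward sense KN(SiMe3)2 would deprotonate the γ-methyl of a tiglate unit carried on the C20 oxygen. The dienolate α-carbon (C4) would add to C5 of a ring B enoate and give the 19,20-lactone A1.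
- Merits: the tether delivers C4 to the α face of C5, so C4, C5 and their relation to C10 are set in one intramolecular step, with no auxiliary and no reliance on kinetic protonation. C7 is present from the start. The C19/C20 lactone, which the chosen plan must avoid, is here the control element.
- Weak points: the B/C/D tricycle with quaternary C8 and C10, the C20 carbinol and an allyl group must exist first, so the hard problem (C8, C9, C10, C13) is only moved upstream. The dienolate can react through its γ-carbon. After ring closure C20 sits at the alcohol level inside a lactone that re-closes whenever it is opened, and it must still be raised to the acid. Alkene reduction, ketal removal, methylenation and C15 oxidation follow.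
- Comparison: on C4 and C5 this road is better. Against it the chosen plan sets the two ring-fusion quaternary carbons and rings B and D in one step from two simple cyclohexenes, and oxidizes C20 from a silyl ether rather than from a lactone.

Alternative 2: The cut is C13–C16, with C12–C16 as a temporary bond. Rh2(OAc)4 would decompose a diazomethyl ketone on C8 and the carbenoid would add to a C12=C13 alkene, giving cyclopropyl ketone A2. Reductive opening of C12–C16 and α-methylenation would then lead to the 16-en-15-one.
- Merits: the C15 oxygen is born on the right carbon, so no allylic oxidation and no epimer correction are needed. All three carboxyls are in place, and this ring D construction is well tried on this skeleton.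
- Weak points: the complete A/B/C triester with quaternary C8 carrying an extra carboxyl, and a correctly placed ring C alkene, must be assembled linearly first. The sense of cyclopropane cleavage depends on orbital overlap with the ketone. The carbenoid can insert into nearby C–H bonds.
- Comparison: in end-game economy this road is superior, since the chosen plan spends steps 17 to 20 on C15 and C20. What the chosen plan offers in return is convergence and the formation of quaternary C8 in the same operation as ring B.

Alternative 3: The cuts are C5–C10 and C3–C4. Me2AlCl would promote an intramolecular Diels–Alder reaction between a diene on C9 and an enoate on the C8 side chain, closing rings A and B together to give A3.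
- Merits: two rings and the stereocentres C4, C5 and C10 form in one step. C4 is set by dienophile geometry and not by an auxiliary. C7, the C15 oxygen and the C16 ketone are carried from the start.
- Weak points: both new bonds end at fully substituted carbons, so the cycloaddition is sterically demanding and its facial selectivity rests on an epimerizable C6. The activating ester on C4 ends up where the C18 methyl must be and has to be reduced to CH3. C19 and C20 arrive as two diaxial silyloxymethyl groups that must both be raised to acids past the lactol/lactone trap. The C1=C2 alkene and the methylenation next to an oxygenated C15 remain.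
- Comparison: in stereocentres per step this road is at least equal. The chosen plan has fewer oxidation-level corrections (only C20) and simpler fragments.

Key step: step 13

Assumption: methylation of the lithio enamine of L-valine tert-butyl ester in toluene with one equivalent of HMPA is taken to give the (R)-keto ester 14. If the sense is the opposite, THF without HMPA or the D-valine ester is used, each of which is known to reverse it.

## Route

Step 1
Reactants: 1 (R)-cyclohex-3-ene-1-carboxylic acid
Product: 2 (1R,4R,5R)-4-iodo-6-oxabicyclo[3.2.1]octan-7-one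
Conditions: I2, KI, NaHCO3, H2O, rt, dark
Reagents that add atoms: iodine, II
Why: Iodolactonization: the carboxylate reaches only the alkene carbon 1,3 to it and on its own face, so oxygen is delivered cis at the future C8 and iodine trans at the future C9; this marks C8 regiospecifically and leaves C13 untouched.

Step 2
Reactants: 2 (1R,4R,5R)-4-iodo-6-oxabicyclo[3.2.1]octan-7-one
Product: 3 (1R,5R)-6-oxabicyclo[3.2.1]oct-3-en-7-one
Conditions: DBU, toluene, 110 °C
Reagents that add atoms: none
Why: E2 dehydrohalogenation with an amidine base; elimination toward the oxygen-bearing bridgehead would give a bridgehead alkene, so only the anti hydrogen on the future C11 is lost and the allylic lactone results.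

Step 3
Reactants: 3 (1R,5R)-6-oxabicyclo[3.2.1]oct-3-en-7-one
Product: 5 (1R,5R)-5-[3-(trimethylsilyl)prop-1-en-2-yl]cyclohex-2-en-1-ol, via bis(silylmethyl) carbinol 4 (not isolated)
Conditions: Me3SiCH2MgCl (5 equiv), CeCl3, THF, −78 °C → rt; then SiO2, CH2Cl2, rt
Reagents that add atoms: (trimethylsilyl)methylmagnesium chloride, C[Si](C)(C)C[Mg]Cl
Why: Cerium-mediated double addition of the silylmethyl Grignard reagent to the lactone carbonyl (the organocerium species is nucleophilic but hardly basic, so C13 is not enolized), then acid-induced Peterson elimination of the tertiary β-hydroxysilane on silica gel; this is a standard conversion of esters and lactones into 2-substituted allylsilanes.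

Step 4
Reactants: 5 (1R,5R)-5-[3-(trimethylsilyl)prop-1-en-2-yl]cyclohex-2-en-1-ol
Product: 6 (5R)-5-[3-(trimethylsilyl)prop-1-en-2-yl]cyclohex-2-en-1-one
Conditions: MnO2, CH2Cl2, rt
Reagents that add atoms: none
Why: Selective oxidation of an allylic alcohol by MnO2; the carbinol centre is erased and the allylsilane is inert to the neutral oxidant.

Step 5
Reactants: 6 (5R)-5-[3-(trimethylsilyl)prop-1-en-2-yl]cyclohex-2-en-1-one
Product: 8 (5R)-5-[3-(trimethylsilyl)prop-1-en-2-yl]cyclohex-1-en-1-yl trifluoromethanesulfonate, via lithium enolate 7 (not isolated)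
Conditions: LiBH(s-Bu)3 (L-Selectride), THF, −78 °C; then PhNTf2, −78 °C → rt
Reagents that add atoms: N-phenylbis(trifluoromethanesulfonimide), O=S(=O)(N(c1ccccc1)S(=O)(=O)C(F)(F)F)C(F)(F)F
Why: Conjugate hydride reduction of a β-unsubstituted cyclohexenone gives the enolate only on the C8–C9 side and O-triflation fixes that regiochemistry; deprotonation of the corresponding 3-substituted cyclohexanone would give both enol triflates.

Step 6
Reactants: 8 (5R)-5-[3-(trimethylsilyl)prop-1-en-2-yl]cyclohex-1-en-1-yl trifluoromethanesulfonate
Product: 9 trimethyl{(5R)-5-[3-(trimethylsilyl)prop-1-en-2-yl]cyclohex-1-en-1-yl}stannane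
Conditions: Me3SnSnMe3, Pd(PPh3)4 (5 mol %), LiCl, THF, 60 °C
Reagents that add atoms: hexamethyldistannane, C[Sn](C)(C)[Sn](C)(C)C
Why: Palladium-catalysed stannylation of an enol triflate with a distannane (oxidative addition, Sn–Sn transmetalation, reductive elimination); LiCl keeps the catalyst turning over and the allylsilane is a spectator.

Step 7
Reactants: 10 methyl 2-oxocyclohexane-1-carboxylate; 11 L-valine tert-butyl ester
Product: 12 methyl 2-{[(2S)-1-tert-butoxy-3-methyl-1-oxobutan-2-yl]amino}cyclohex-1-ene-1-carboxylate
Conditions: p-TsOH (cat.), toluene, reflux, Dean–Stark trap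
Reagents that add atoms: none
Why: Acid-catalysed condensation of the β-keto ester with the primary amine gives the hydrogen-bonded conjugated enamine, driven by azeotropic removal of water.

Step 8
Reactants: 12 methyl 2-{[(2S)-1-tert-butoxy-3-methyl-1-oxobutan-2-yl]amino}cyclohex-1-ene-1-carboxylate
Product: 14 methyl (1R)-1-methyl-2-oxocyclohexane-1-carboxylate, via N-alkyl imine 13 (not isolated)
Conditions: LiN(i-Pr)2, toluene, HMPA (1 equiv), −78 °C; MeI, −78 → −20 °C; then 1 M aq. HCl, rt
Reagents that add atoms: iodomethane, CI; water, O
Why: Auxiliary-controlled alkylation of the chelated lithio enamine: the valine isopropyl and tert-butoxycarbonyl groups leave one face of the aza-enolate open to MeI, and mild acid then hydrolyses the imine to the quaternary keto ester and returns the amino ester; this enamine alkylation of cyclic β-keto esters is an established route to α,α-disubstituted β-keto esters of high ee.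

Step 9
Reactants: 14 methyl (1R)-1-methyl-2-oxocyclohexane-1-carboxylate
Product: 15 methyl (1R,3RS)-3-(hydroxymethyl)-1-methyl-2-oxocyclohexane-1-carboxylate
Conditions: LiN(i-Pr)2, THF, −78 °C; HCHO (gas, from paraformaldehyde), −78 → −40 °C; aq. NH4Cl
Reagents that add atoms: formaldehyde, C=O
Why: C4 is quaternary, so the amide base can enolize only toward the future C10; aldol addition to monomeric formaldehyde installs C20, and the new stereocentre is of no consequence because C10 becomes sp2 in step 11.

Step 10
Reactants: 15 methyl (1R,3RS)-3-(hydroxymethyl)-1-methyl-2-oxocyclohexane-1-carboxylate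
Product: 16 methyl (1R,3RS)-3-{[(tert-butyldiphenylsilyl)oxy]methyl}-1-methyl-2-oxocyclohexane-1-carboxylate
Conditions: t-BuPh2SiCl, imidazole, CH2Cl2, 0 °C → rt
Reagents that add atoms: tert-butyl(chloro)diphenylsilane, CC(C)(C)[Si](Cl)(c1ccccc1)c1ccccc1
Why: Standard silylation of a primary alcohol; this silyl ether is chosen because it should survive BF3·OEt2, strong bases, palladium catalysis and Mg/MeOH.

Step 11
Reactants: 16 methyl (1R,3RS)-3-{[(tert-butyldiphenylsilyl)oxy]methyl}-1-methyl-2-oxocyclohexane-1-carboxylate
Product: 17 methyl (1R)-3-{[(tert-butyldiphenylsilyl)oxy]methyl}-1-methyl-2-{[(trifluoromethyl)sulfonyl]oxy}cyclohex-2-ene-1-carboxylate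
Conditions: KN(SiMe3)2, THF, −78 °C; PhNTf2, −78 → 0 °C
Reagents that add atoms: N-phenylbis(trifluoromethanesulfonimide), O=S(=O)(N(c1ccccc1)S(=O)(=O)C(F)(F)F)C(F)(F)F
Why: Deprotonation at the only α-hydrogen and O-sulfonylation give the tetrasubstituted enol triflate; low temperature and immediate trapping keep the β-silyloxy enolate from eliminating.

Step 12
Reactants: 17 methyl (1R)-3-{[(tert-butyldiphenylsilyl)oxy]methyl}-1-methyl-2-{[(trifluoromethyl)sulfonyl]oxy}cyclohex-2-ene-1-carboxylate; 9 trimethyl{(5R)-5-[3-(trimethylsilyl)prop-1-en-2-yl]cyclohex-1-en-1-yl}stannane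
Product: 18 methyl (1R)-3-{[(tert-butyldiphenylsilyl)oxy]methyl}-1-methyl-2-{(5R)-5-[3-(trimethylsilyl)prop-1-en-2-yl]cyclohex-1-ene-1-carbonyl}cyclohex-2-ene-1-carboxylate
Conditions: Pd(PPh3)4 (5 mol %), LiCl, CO (3 atm), THF, 55–65 °C
Reagents that add atoms: carbon monoxide, [C-]#[O+]
Why: Carbonylative Stille coupling: oxidative addition of the enol triflate to zerovalent palladium, CO insertion to the acylpalladium, transmetalation from the alkenylstannane and reductive elimination give the divinyl ketone; this coupling is the classical entry to Nazarov substrates and tolerates allylsilane, ester and silyl ether.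

Step 13
Reactants: 18 methyl (1R)-3-{[(tert-butyldiphenylsilyl)oxy]methyl}-1-methyl-2-{(5R)-5-[3-(trimethylsilyl)prop-1-en-2-yl]cyclohex-1-ene-1-carbonyl}cyclohex-2-ene-1-carboxylate
Product: 20 methyl 20-[(tert-butyldiphenylsilyl)oxy]-6-oxo-7-nor-ent-gibberell-16-en-19-oate (tetracyclic 6-ketone; H5 and H9 β, C19 and C20 α, C15 β on C8), via oxyallyl cation 19 (not isolated)
Conditions: BF3·OEt2 (1.5 equiv), 2,6-di-tert-butyl-4-methylpyridine (0.3 equiv), CH2Cl2, −78 → −30 °C; then aq. NaHCO3
Reagents that add atoms: none
Why: BF3 binds the C6 carbonyl and the 3-oxidopentadienyl cation, in its U-shaped form, closes by thermal conrotatory 4π electrocyclization to form C9–C10 and the five-membered ring B, giving the 2-oxidocyclopentenyl cation 19; the closest known reaction type is the interrupted Nazarov cyclization in which the oxyallyl cation is intercepted by an allylsilane or a tethered olefin. Conrotation turns the outside groups C1 and C11 trans, so C20 and H9 are necessarily anti, which sets C9 and C10 relative to each other. The selectivity the step needs is the sense of rotation relative to C4 and C13: in ring C the half-chair with the C13 side chain pseudo-equatorial passes directly into a chair only if C11 swings toward the C13 side, which puts the new C9–C10 bond trans to the side chain, and in ring A the half-chair with the C4 ester pseudo-axial (turned away from the BF3-bound oxygen) passes into a chair only if C20 swings to the ester face, which avoids a developing CH3/C20 syn-diaxial contact; both biases call for the same rotation, so the (R)-C4/(R)-C13 pairing should be matched. C8 is then attacked by the terminal allylsilane carbon C15 in a five-membered cation–olefin closure that is endocyclic with respect to the nucleophilic alkene (ring D), and loss of the silyl group from the β-silyl cation leaves the C16=C17 methylene. C8 is set by C13, because the side chain can reach only the lobe on its own face of ring C; for this diastereomer that is the H9 face and ring C must pass through a twist-boat. C4 and C10 are quaternary, so the cation cannot lose a proton on the ring A side, and low temperature with a hindered pyridine should suppress proton loss from C9 or C14 and protodesilylation. Aqueous quench protonates the C5 enol, expected on the β face since C19 and C20 screen the α face; this centre is planarized again in step 14.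

Step 14
Reactants: 20 methyl 20-[(tert-butyldiphenylsilyl)oxy]-6-oxo-7-nor-ent-gibberell-16-en-19-oate
Product: 21 methyl 20-[(tert-butyldiphenylsilyl)oxy]-6-{[(trifluoromethyl)sulfonyl]oxy}-7-nor-ent-gibberella-5,16-dien-19-oate
Conditions: KN(SiMe3)2, THF, −78 → 0 °C; N-(5-chloropyridin-2-yl)bis(trifluoromethanesulfonimide), −78 °C → rt
Reagents that add atoms: N-(5-chloropyridin-2-yl)bis(trifluoromethanesulfonimide), FC(F)(F)S(=O)(=O)N(c1ccc(Cl)cn1)S(=O)(=O)C(F)(F)F
Why: C8 is quaternary, so the base can remove only H5; O-sulfonylation of the tetrasubstituted enolate with the more reactive pyridyl triflimide gives the C5=C6 enol triflate and erases C5.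

Step 15
Reactants: 21 methyl 20-[(tert-butyldiphenylsilyl)oxy]-6-{[(trifluoromethyl)sulfonyl]oxy}-7-nor-ent-gibberella-5,16-dien-19-oate
Product: 22 dimethyl 20-[(tert-butyldiphenylsilyl)oxy]-ent-gibberella-5,16-diene-7,19-dioate
Conditions: Pd(OAc)2 (10 mol %), 1,3-bis(diphenylphosphino)propane, Et3N, CO (1 atm), MeOH–DMF, 70 °C
Reagents that add atoms: carbon monoxide, [C-]#[O+]; methanol, CO
Why: Palladium-catalysed alkoxycarbonylation of an enol triflate (oxidative addition, CO insertion, methanolysis) creates the C6–C7 bond; a chelating bisphosphine is used because the triflate is flanked by C8 and the fully substituted C5.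

Step 16
Reactants: 22 dimethyl 20-[(tert-butyldiphenylsilyl)oxy]-ent-gibberella-5,16-diene-7,19-dioate
Product: 23 dimethyl 20-[(tert-butyldiphenylsilyl)oxy]-ent-gibberell-16-ene-7,19-dioate (H5 β, H6 α, C7 β)
Conditions: Mg, MeOH, 0 °C → rt; then NaOMe, MeOH, 50 °C
Reagents that add atoms: none
Why: Single-electron (dissolving-metal type) conjugate reduction of the α,β-unsaturated ester, which leaves isolated alkenes alone: C5 should be protonated by methanol on the β face because the α face is closed by the axial C19 ester and C20 silyloxymethyl group, giving the trans A/B fusion. Methoxide then equilibrates C6 to the more stable 6β-ester, which is trans to C4 and has only C15 as a cis neighbour.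

Step 17
Reactants: 23 dimethyl 20-[(tert-butyldiphenylsilyl)oxy]-ent-gibberell-16-ene-7,19-dioate
Product: 24 dimethyl 20-[(tert-butyldiphenylsilyl)oxy]-15α-hydroxy-ent-gibberell-16-ene-7,19-dioate (15-OH exo, syn to C14)
Conditions: SeO2 (0.5 equiv), t-BuOOH, CH2Cl2, rt
Reagents that add atoms: selenium dioxide, O=[Se]=O; tert-butyl hydroperoxide, CC(C)(C)OO
Why: Allylic hydroxylation by SeO2 (ene reaction at C17 with removal of a C15 hydrogen, then [2,3]-sigmatropic shift) with the hydroperoxide as terminal oxidant; C15 is the only allylic position that can react since C13 is a bridgehead, and oxygen should arrive on the exposed exo face of ring D, as is the rule for kaurene- and gibberellin-type 16-enes.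

Step 18
Reactants: 24 dimethyl 20-[(tert-butyldiphenylsilyl)oxy]-15α-hydroxy-ent-gibberell-16-ene-7,19-dioate
Product: 25 dimethyl 15α,20-dihydroxy-ent-gibberell-16-ene-7,19-dioate
Conditions: HF·pyridine, pyridine, THF, 0 °C → rt; crude product used at once
Reagents that add atoms: none
Why: Cleavage of the primary silyl ether by buffered HF, chosen so that no alkoxide is formed that would attack the neighbouring C19 or C7 ester; the diol is oxidized immediately in step 19.

Step 19
Reactants: 25 dimethyl 15α,20-dihydroxy-ent-gibberell-16-ene-7,19-dioate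
Product: 26 7,19-dimethyl hydrogen 15-oxo-ent-gibberell-16-ene-7,19,20-trioate (20-carboxylic acid)
Conditions: CrO3, H2SO4, H2O (Jones reagent), acetone, 0 °C
Reagents that add atoms: chromium trioxide, O=[Cr](=O)=O; water, O
Why: Jones oxidation takes both hydroxyls in one operation: the allylic 15-alcohol gives the 16-en-15-one and the neopentyl C20 alcohol goes through the aldehyde hydrate to the acid; chromate oxidation at 0 °C is expected to be far faster than acid-catalysed lactonization or isomerization of the methylene group.

Step 20
Reactants: 26 7,19-dimethyl hydrogen 15-oxo-ent-gibberell-16-ene-7,19,20-trioate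
Product: 27 7,19-dimethyl hydrogen 15β-hydroxy-ent-gibberell-16-ene-7,19,20-trioate (15-OH endo, toward C9)
Conditions: NaBH4 (excess), CeCl3·7H2O, MeOH, −78 → −20 °C
Reagents that add atoms: none
Why: Luche 1,2-reduction of the α-methylene ketone; hydride should be delivered to the exo face of the bicyclo[3.2.1]octenone, the endo face being screened by H9 and the three-carbon bridge, so the hydroxyl ends on the endo face, which is the 15β configuration of the target.

Step 21
Reactants: 27 7,19-dimethyl hydrogen 15β-hydroxy-ent-gibberell-16-ene-7,19,20-trioate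
Product: 28 15β-hydroxy-ent-gibberell-16-ene-7,19,20-trioic acid (the target gibberellin triacid)
Conditions: n-PrSLi, HMPA, rt → 50 °C; then cold aq. HCl to pH 3
Reagents that add atoms: none
Why: SN2 demethylation by thiolate at the ester methyl groups (O-alkyl cleavage), which does not depend on access to the shielded C19 carbonyl and needs neither hot hydroxide nor acid; the allylic alcohol and alkene are inert, C6 is already in its stable configuration, and brief cold acidification frees the triacid without allylic rearrangement.

## Compound list

1 | (R)-cyclohex-3-ene-1-carboxylic acid | OC(=O)[C@H]1CC=CCC1 | starting material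
2 | (1R,4R,5R)-4-iodo-6-oxabicyclo[3.2.1]octan-7-one | O=C1O[C@@H]2C[C@H]1CC[C@H]2I | intermediate
3 | (1R,5R)-6-oxabicyclo[3.2.1]oct-3-en-7-one | O=C1O[C@@H]2C[C@H]1CC=C2 | intermediate
4 | (1R,5R)-5-[2-hydroxy-1,3-bis(trimethylsilyl)propan-2-yl]cyclohex-2-en-1-ol | C[Si](C)(C)CC(O)(C[Si](C)(C)C)[C@H]1C[C@@H](O)C=CC1 | intermediate (not isolated)
5 | (1R,5R)-5-[3-(trimethylsilyl)prop-1-en-2-yl]cyclohex-2-en-1-ol | C[Si](C)(C)CC(=C)[C@H]1C[C@@H](O)C=CC1 | intermediate
6 | (5R)-5-[3-(trimethylsilyl)prop-1-en-2-yl]cyclohex-2-en-1-one | C[Si](C)(C)CC(=C)[C@H]1CC(=O)C=CC1 | intermediate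
7 | lithium (5R)-5-[3-(trimethylsilyl)prop-1-en-2-yl]cyclohex-1-en-1-olate | [Li+].[O-]C1=CCC[C@H](C1)C(=C)C[Si](C)(C)C | intermediate (not isolated)
8 | (5R)-5-[3-(trimethylsilyl)prop-1-en-2-yl]cyclohex-1-en-1-yl trifluoromethanesulfonate | C[Si](C)(C)CC(=C)[C@@H]1CCC=C(C1)OS(=O)(=O)C(F)(F)F | intermediate
9 | trimethyl{(5R)-5-[3-(trimethylsilyl)prop-1-en-2-yl]cyclohex-1-en-1-yl}stannane | C[Si](C)(C)CC(=C)[C@@H]1CCC=C(C1)[Sn](C)(C)C | intermediate
10 | methyl 2-oxocyclohexane-1-carboxylate | COC(=O)C1CCCCC1=O | starting material
11 | L-valine tert-butyl ester | CC(C)[C@H](N)C(=O)OC(C)(C)C | starting material (auxiliary, recovered in step 8)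
12 | methyl 2-{[(2S)-1-tert-butoxy-3-methyl-1-oxobutan-2-yl]amino}cyclohex-1-ene-1-carboxylate | COC(=O)C1=C(N[C@@H](C(C)C)C(=O)OC(C)(C)C)CCCC1 | intermediate
13 | methyl (1R)-2-{[(2S)-1-tert-butoxy-3-methyl-1-oxobutan-2-yl]imino}-1-methylcyclohexane-1-carboxylate | COC(=O)[C@]1(C)CCCCC1=N[C@@H](C(C)C)C(=O)OC(C)(C)C | intermediate (not isolated)
14 | methyl (1R)-1-methyl-2-oxocyclohexane-1-carboxylate | COC(=O)[C@]1(C)CCCCC1=O | intermediate
15 | methyl (1R,3RS)-3-(hydroxymethyl)-1-methyl-2-oxocyclohexane-1-carboxylate (C3 epimers) | COC(=O)[C@]1(C)CCCC(CO)C1=O | intermediate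
16 | methyl (1R,3RS)-3-{[(tert-butyldiphenylsilyl)oxy]methyl}-1-methyl-2-oxocyclohexane-1-carboxylate (C3 epimers) | COC(=O)[C@]1(C)CCCC(CO[Si](c2ccccc2)(c2ccccc2)C(C)(C)C)C1=O | intermediate
17 | methyl (1R)-3-{[(tert-butyldiphenylsilyl)oxy]methyl}-1-methyl-2-{[(trifluoromethyl)sulfonyl]oxy}cyclohex-2-ene-1-carboxylate | COC(=O)[C@]1(C)CCCC(CO[Si](c2ccccc2)(c2ccccc2)C(C)(C)C)=C1OS(=O)(=O)C(F)(F)F | intermediate
18 | methyl (1R)-3-{[(tert-butyldiphenylsilyl)oxy]methyl}-1-methyl-2-{(5R)-5-[3-(trimethylsilyl)prop-1-en-2-yl]cyclohex-1-ene-1-carbonyl}cyclohex-2-ene-1-carboxylate (ring A–ring C dienone) | C[Si](C)(C)CC(=C)[C@@H]1CCC=C(C1)C(=O)C2=C(CO[Si](c3ccccc3)(c3ccccc3)C(C)(C)C)CCC[C@@]2(C)C(=O)OC | intermediate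
19 | BF3-bound 2-oxidocyclopentenyl (oxyallyl) cation: rings A, B and C closed, charge shared by C5 and C8, C13 allylsilane intact | C[Si](C)(C)CC(=C)[C@@H]1CC[C@@H]2[C+](C1)C(O[B-](F)(F)F)=C3[C@@]2(CO[Si](c4ccccc4)(c4ccccc4)C(C)(C)C)CCC[C@@]3(C)C(=O)OC | intermediate (not isolated)
20 | methyl 20-[(tert-butyldiphenylsilyl)oxy]-6-oxo-7-nor-ent-gibberell-16-en-19-oate (H5 β as drawn) | C=C1[C@@H]2CC[C@H]3[C@]4(CO[Si](c5ccccc5)(c5ccccc5)C(C)(C)C)CCC[C@@](C)(C(=O)OC)[C@H]4C(=O)[C@]3(C2)C1 | intermediate
21 | methyl 20-[(tert-butyldiphenylsilyl)oxy]-6-{[(trifluoromethyl)sulfonyl]oxy}-7-nor-ent-gibberella-5,16-dien-19-oate | C=C1[C@@H]2CC[C@H]3[C@]4(CO[Si](c5ccccc5)(c5ccccc5)C(C)(C)C)CCC[C@@](C)(C(=O)OC)C4=C(OS(=O)(=O)C(F)(F)F)[C@]3(C2)C1 | intermediate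
22 | dimethyl 20-[(tert-butyldiphenylsilyl)oxy]-ent-gibberella-5,16-diene-7,19-dioate | C=C1[C@@H]2CC[C@H]3[C@]4(CO[Si](c5ccccc5)(c5ccccc5)C(C)(C)C)CCC[C@@](C)(C(=O)OC)C4=C(C(=O)OC)[C@]3(C2)C1 | intermediate
23 | dimethyl 20-[(tert-butyldiphenylsilyl)oxy]-ent-gibberell-16-ene-7,19-dioate | C=C1[C@@H]2CC[C@H]3[C@]4(CO[Si](c5ccccc5)(c5ccccc5)C(C)(C)C)CCC[C@@](C)(C(=O)OC)[C@H]4[C@H](C(=O)OC)[C@]3(C2)C1 | intermediate
24 | dimethyl 20-[(tert-butyldiphenylsilyl)oxy]-15α-hydroxy-ent-gibberell-16-ene-7,19-dioate | C=C1[C@@H]2CC[C@H]3[C@]4(CO[Si](c5ccccc5)(c5ccccc5)C(C)(C)C)CCC[C@@](C)(C(=O)OC)[C@H]4[C@H](C(=O)OC)[C@]3(C2)[C@H]1O | intermediate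
25 | dimethyl 15α,20-dihydroxy-ent-gibberell-16-ene-7,19-dioate | C=C1[C@@H]2CC[C@H]3[C@]4(CO)CCC[C@@](C)(C(=O)OC)[C@H]4[C@H](C(=O)OC)[C@]3(C2)[C@H]1O | intermediate
26 | 7,19-dimethyl hydrogen 15-oxo-ent-gibberell-16-ene-7,19,20-trioate | C=C1[C@@H]2CC[C@H]3[C@]4(C(=O)O)CCC[C@@](C)(C(=O)OC)[C@H]4[C@H](C(=O)OC)[C@]3(C2)C1=O | intermediate
27 | 7,19-dimethyl hydrogen 15β-hydroxy-ent-gibberell-16-ene-7,19,20-trioate | C=C1[C@@H]2CC[C@H]3[C@]4(C(=O)O)CCC[C@@](C)(C(=O)OC)[C@H]4[C@H](C(=O)OC)[C@]3(C2)[C@@H]1O | intermediate
28 | 15β-hydroxy-ent-gibberell-16-ene-7,19,20-trioic acid (target gibberellin triacid; 15-OH endo, toward C9) | C=C1[C@@H]2CC[C@H]3[C@]4(C(=O)O)CCC[C@@](C)(C(=O)O)[C@H]4[C@H](C(=O)O)[C@]3(C2)[C@@H]1O | target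

## Step count and least certain steps

Total: 21 steps. Longest linear sequence: 16 steps (steps 1–6 and 12–21); the ring A branch (steps 7–11) joins at step 12.

**Step 13 (key step).** Three processes threaten it. The electrocyclization may rotate in the sense opposite to that predicted, since the two substrate biases are modest. The cation may lose a proton from C9 or C14 before the allylsilane reaches C8, since that capture needs a twist-boat ring C. The allylsilane may add in conjugate fashion to C9 before ring B closes. The fallback separates ring D formation from the electrocyclization and sets out from 18. A reductive Nazarov cyclization (BF3·OEt2, Et3SiH, CH2Cl2, −78 °C → rt) would give the tricyclic 6-ketone F1, which has hydrogen at C8 and keeps the allylsilane. Bromodesilylation with allylic transposition (N-bromosuccinimide, CH2Cl2, −78 °C) would give the 2-(bromomethyl)allyl ketone F2. KN(SiMe3)2 in THF would then close ring D by intramolecular alkylation of the C8 enolate, the classical bicyclo[3.2.1]octane closure; the C5 enolate cannot reach the bromide and returns by proton transfer. The path comes back at 20. The sense of conrotation remains under substrate control in both versions.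

**Step 12.** The triflate carbon of 17 lies between quaternary C4 and the substituted C10, so oxidative addition and acyl transfer may be slow and direct coupling without CO insertion may compete. The fallback sets out from 17 and 9. Palladium-catalysed formylation of 17 (Pd(PPh3)4, CO, Bu3SnH, THF, 50 °C) would give the ring A enal F3. Tin–lithium exchange on 9 (MeLi, THF, −78 °C) would give the ring C alkenyllithium F4, which adds to the aldehyde in preference to the hindered ester to give the bis-allylic alcohol F5. Dess–Martin oxidation returns to the route at 18.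

**Step 16.** Electron transfer to the tetrasubstituted enoate, flanked by two quaternary carbons, may be too slow, or protonation at C5 may take place on the α face. This fallback also bypasses steps 14 and 15. It sets out from 20 and keeps the C5 configuration obtained on quenching step 13. Corey–Chaykovsky methylenation (Me3S+ I−, n-BuLi, THF, 0 °C) would give the C6 spiro-epoxide F6. Meinwald rearrangement (BF3·OEt2, CH2Cl2, −78 °C) with K2CO3/MeOH equilibration of C6 would give the 7-aldehyde F7. Pinnick oxidation (NaClO2, NaH2PO4, 2-methyl-2-butene) would give the 7-acid F8, and Me3SiCHN2 returns to the route at 23. Its own weak point is possible epimerization at C5 under the basic ylide.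

**Step 18 (with step 19).** While the silyl ether is being cleaved, the freed C20 hydroxyl may close onto the C19 ester, or the 15α-hydroxyl onto the C7 ester, before oxidation. The fallback removes the electrophiles first and sets out from 24. n-PrSLi in HMPA would demethylate both esters to the 15α-hydroxy-20-silyloxy diacid F9, kept as its carboxylate salt. Bu4NF in THF would then free the diol diacid F10 as a bis(tetrabutylammonium) salt, in which no lactonization is possible. TEMPO (cat.) with PhI(OAc)2 in MeCN/aq. NaHCO3 would oxidize both hydroxyls to the 15-oxo triacid F11. Luche reduction as in step 20 comes back to the route at 28.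

**Step 20.** Hydride may enter on the endo face and return the 15α-alcohol, or add 1,4. The fallback replaces substrate control by reagent control and sets out from 26. Me3SiCHN2 would give the 15-oxo trimethyl ester F12, which protects the acid from borane. Corey–Bakshi–Shibata reduction (BH3·SMe2 with the 2-methyl-CBS-oxazaborolidine enantiomer that delivers hydride to the exo face, THF, −30 °C) would give the 15β-hydroxy trimethyl ester F13. The thiolate demethylation of step 21, now on three esters, comes back to the route at 28.

## Further compounds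

F1 | step 13 | tricyclic 6-ketone from reductive Nazarov cyclization (H at C8, C13 allylsilane intact; C5 and C8 epimers) | C[Si](C)(C)CC(=C)[C@@H]1CC[C@@H]2C(C1)C(=O)C3[C@@]2(CO[Si](c4ccccc4)(c4ccccc4)C(C)(C)C)CCC[C@@]3(C)C(=O)OC
F2 | step 13 | tricyclic 6-ketone with 2-(bromomethyl)allyl group on C13 (C5 and C8 epimers) | BrCC(=C)[C@@H]1CC[C@@H]2C(C1)C(=O)C3[C@@]2(CO[Si](c4ccccc4)(c4ccccc4)C(C)(C)C)CCC[C@@]3(C)C(=O)OC
F3 | step 12 | methyl (1R)-3-{[(tert-butyldiphenylsilyl)oxy]methyl}-2-formyl-1-methylcyclohex-2-ene-1-carboxylate | COC(=O)[C@]1(C)CCCC(CO[Si](c2ccccc2)(c2ccccc2)C(C)(C)C)=C1C=O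
F4 | step 12 | {(5R)-5-[3-(trimethylsilyl)prop-1-en-2-yl]cyclohex-1-en-1-yl}lithium | [Li]C1=CCC[C@H](C1)C(=C)C[Si](C)(C)C
F5 | step 12 | bis-allylic alcohol corresponding to dienone 18 (carbinol epimers) | C[Si](C)(C)CC(=C)[C@@H]1CCC=C(C1)C(O)C2=C(CO[Si](c3ccccc3)(c3ccccc3)C(C)(C)C)CCC[C@@]2(C)C(=O)OC
F6 | step 16 | C6 spiro-epoxide of ketone 20 (either C6 epimer) | C=C1[C@@H]2CC[C@H]3[C@]4(CO[Si](c5ccccc5)(c5ccccc5)C(C)(C)C)CCC[C@@](C)(C(=O)OC)[C@H]4C6(CO6)[C@]3(C2)C1
F7 | step 16 | methyl 20-[(tert-butyldiphenylsilyl)oxy]-7-oxo-ent-gibberell-16-en-19-oate (6β-aldehyde) | C=C1[C@@H]2CC[C@H]3[C@]4(CO[Si](c5ccccc5)(c5ccccc5)C(C)(C)C)CCC[C@@](C)(C(=O)OC)[C@H]4[C@H](C=O)[C@]3(C2)C1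
F8 | step 16 | 19-methyl hydrogen 20-[(tert-butyldiphenylsilyl)oxy]-ent-gibberell-16-ene-7,19-dioate (7-acid) | C=C1[C@@H]2CC[C@H]3[C@]4(CO[Si](c5ccccc5)(c5ccccc5)C(C)(C)C)CCC[C@@](C)(C(=O)OC)[C@H]4[C@H](C(=O)O)[C@]3(C2)C1
F9 | step 18 | 20-[(tert-butyldiphenylsilyl)oxy]-15α-hydroxy-ent-gibberell-16-ene-7,19-dioic acid | C=C1[C@@H]2CC[C@H]3[C@]4(CO[Si](c5ccccc5)(c5ccccc5)C(C)(C)C)CCC[C@@](C)(C(=O)O)[C@H]4[C@H](C(=O)O)[C@]3(C2)[C@H]1O
F10 | step 18 | 15α,20-dihydroxy-ent-gibberell-16-ene-7,19-dioic acid (neutral form of the salt) | C=C1[C@@H]2CC[C@H]3[C@]4(CO)CCC[C@@](C)(C(=O)O)[C@H]4[C@H](C(=O)O)[C@]3(C2)[C@H]1O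
F11 | step 18 | 15-oxo-ent-gibberell-16-ene-7,19,20-trioic acid | C=C1[C@@H]2CC[C@H]3[C@]4(C(=O)O)CCC[C@@](C)(C(=O)O)[C@H]4[C@H](C(=O)O)[C@]3(C2)C1=O
F12 | step 20 | trimethyl 15-oxo-ent-gibberell-16-ene-7,19,20-trioate | C=C1[C@@H]2CC[C@H]3[C@]4(C(=O)OC)CCC[C@@](C)(C(=O)OC)[C@H]4[C@H](C(=O)OC)[C@]3(C2)C1=O
F13 | step 20 | trimethyl 15β-hydroxy-ent-gibberell-16-ene-7,19,20-trioate | C=C1[C@@H]2CC[C@H]3[C@]4(C(=O)OC)CCC[C@@](C)(C(=O)OC)[C@H]4[C@H](C(=O)OC)[C@]3(C2)[C@@H]1O
A1 | alternative 1 | 19,20-lactone with vinyl and methyl on quaternary C4, allyl on C10, 16-ketone as dioxolane, C7 methyl ester | C=C[C@@]1(C)C(=O)OC[C@@]2(CC=C)[C@@H]1[C@H](C(=O)OC)[C@]34C[C@H](C5(OCCO5)C3)CC[C@H]42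
A2 | alternative 2 | 12,16-cyclo 15-ketone (cyclopropyl ketone), 7,19,20-trimethyl ester | [C@@H]15[C@@H]2[C@H]5C[C@H]3[C@]4(C(=O)OC)CCC[C@@](C)(C(=O)OC)[C@H]4[C@H](C(=O)OC)[C@]3(C2)C1=O
A3 | alternative 3 | tetracyclic Diels–Alder adduct with C1=C2, ester on C4, silyloxymethyls as C19 and C20, 15-silyloxy-16-ketone | O=C1[C@@H]2CC[C@H]3[C@]4(CO[Si](C)(C)C(C)(C)C)C=CC[C@@](C(=O)OC)(CO[Si](C)(C)C(C)(C)C)[C@H]4[C@H](C(=O)OC)[C@]3(C2)[C@@H]1O[Si](C)(C)C(C)(C)C
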